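**Plan**

- The target is (2R)-β-tocotrienol. Side-chain carbons are numbered C1' to C12' outward from chroman C2; the benzene ring is ring A and the dihydropyran ring is ring B.
- Retrosynthetic cuts, in order: C6'–C7' (alkyl–alkenyl union); C5'=C6' (methylenation) and the C5' oxidation level (allylic C–H oxidation of a prenyl end); O1–C8a of ring B (back to a quinone carrying a tertiary alcohol); C4–C4a (aryl–alkyl coupling).
- Enabling feature: C6' is the unsubstituted terminus of the 1,3-diene C3'=C4'(CH3)–C5'=C6', the only unhindered alkene of the chroman half, so 9-BBN places boron there alone. C7' is the hydrogen-bearing sp2 carbon of C7'=C8'(CH3), which is the terminal carbon of an alkyne after syn methylalumination. The extra C5'=C6' unsaturation is the helper and is consumed in the event.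
- Forward order: ring A is bought as a hydroquinone dimethyl ether, brominated and joined at C4a to hydroborated (R)-linalool. Oxidation to the quinone, ketal closure of ring B at C8a and reductive re-aromatisation give the chromanol. The prenyl end is oxidised at C5' and methylenated, and the chain is completed by one-flask hydroboration and coupling with the C7'–C12' iodide.
- Stereochemistry: C2 (R) is the carbinol carbon of (R)-linalool and none of its bonds is broken. E at C3'=C4' comes from E-selective SeO2 oxidation, E at C7'=C8' from syn carboalumination, and both are retained in the coupling.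

Key step: step 10

Assumption: commercial (R)-(−)-linalool of high enantiomeric purity is used; its enantiomeric purity is carried unchanged into C2 of the target.

**Route**

Step 1
Reactants: 1 6-methylhept-5-en-2-one
Product: 3 6-methylhept-5-en-1-yne, via enol phosphate 2 (not isolated)
Conditions: LiN(iPr)2 (1.05 equiv), THF, −78 °C; ClP(O)(OEt)2 (1.1 equiv), −78 °C → rt; then LiN(iPr)2 (2.3 equiv), THF, −78 °C → rt; aq. NH4Cl
Reagents that add atoms: none
Why: The kinetic enolate forms at the methyl group, is trapped on oxygen as the enol phosphate, and double elimination with excess amide base should give the terminal alkyne (methyl ketone to alkyne conversion via an enol phosphate), the trisubstituted alkene being inert and no stereocenter being involved.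

Step 2
Reactants: 3 6-methylhept-5-en-1-yne
Product: 5 (1E)-1-iodo-2,6-dimethylhepta-1,5-diene, via alkenylalane 4 (not isolated)
Conditions: Me3Al (2.0 equiv), Cp2ZrCl2 (0.25 equiv), CH2Cl2, 0 °C → rt; then I2 (1.2 equiv), THF, −30 → 0 °C
Reagents that add atoms: trimethylaluminium, C[Al](C)C; iodine, [I][I]
Why: Zirconium-catalysed methylalumination (Negishi carboalumination) delivers CH3 and Al syn across the terminal alkyne with Al on the terminal carbon, and iodinolysis of the C–Al bond with retention should give the E iodide, while the trisubstituted alkene does not carboaluminate.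

Step 3
Reactants: 6 1,4-dimethoxy-2,5-dimethylbenzene
Product: 7 1-bromo-2,5-dimethoxy-3,6-dimethylbenzene
Conditions: NBS (1.05 equiv), MeCN, 0 °C → rt, dark
Reagents that add atoms: N-bromosuccinimide, O=C1CCC(=O)N1Br
Why: Electrophilic aromatic bromination of the doubly methoxy-activated ring, whose two free positions are equivalent by symmetry, should stop at the monobromide with one equivalent of NBS because the first bromine deactivates the ring.

Step 4
Reactants: 8 (R)-linalool [(3R)-3,7-dimethylocta-1,6-dien-3-ol]; 7 1-bromo-2,5-dimethoxy-3,6-dimethylbenzene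
Product: 10 (3R)-1-(2,5-dimethoxy-3,6-dimethylphenyl)-3,7-dimethyloct-6-en-3-ol, via alkylborane 9 (not isolated)
Conditions: 9-BBN (0.5 M in THF, 1.3 equiv), 0 °C → rt; then 7 (0.85 equiv), Pd(OAc)2 (3 mol%), SPhos (6 mol%), 3 M aq. K3PO4 (3 equiv), THF, 65 °C
Reagents that add atoms: none
Why: 9-BBN hydroborates only the monosubstituted vinyl group (boron on the terminal carbon, the hindered tertiary hydroxyl reacting far more slowly), and B-alkyl Suzuki–Miyaura coupling under a bulky electron-rich biarylphosphine joins this primary alkyl group to the di-ortho-substituted aryl bromide; no bond to the carbinol carbon is touched, so the R configuration of 8 is carried into 10.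

Step 5
Reactants: 10 (3R)-1-(2,5-dimethoxy-3,6-dimethylphenyl)-3,7-dimethyloct-6-en-3-ol
Product: 11 2-[(3R)-3-hydroxy-3,7-dimethyloct-6-en-1-yl]-3,6-dimethyl-1,4-benzoquinone
Conditions: (NH4)2Ce(NO3)6 (2.5 equiv), MeCN/H2O 2:1, 0 °C, 20 min
Reagents that add atoms: water, O
Why: Oxidative demethylation of the hydroquinone dimethyl ether by the cerium reagent (two one-electron oxidations, water adding to the ring and methanol leaving) is fast at 0 °C and should outpace any attack on the isolated alkene or the tertiary alcohol, and the stereocenter is untouched.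

Step 6
Reactants: 11 2-[(3R)-3-hydroxy-3,7-dimethyloct-6-en-1-yl]-3,6-dimethyl-1,4-benzoquinone
Product: 13 (2R)-2,5,8-trimethyl-2-(4-methylpent-3-en-1-yl)chroman-6-ol, via cyclic methyl ketal 12 (not isolated)
Conditions: HC(OMe)3 (3 equiv), MeOH, p-TsOH·H2O (5 mol%), rt; then Zn dust (5 equiv), AcOH (10 equiv), 0 °C → rt, argon
Reagents that add atoms: none
Why: The tertiary hydroxyl adds to the neighbouring quinone carbonyl and methanol completes a cyclic mixed ketal of the 8a-alkoxy-tocopherone type (orthoformate removes the water), and two-electron reduction of this quinone monoketal by zinc should expel the pseudo-axial methoxy group and re-aromatise ring A to the chroman-6-ol; the tertiary C–O bond is never broken, so C2 of the chroman is obtained as R with retention.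

Step 7
Reactants: 13 (2R)-2,5,8-trimethyl-2-(4-methylpent-3-en-1-yl)chroman-6-ol
Product: 14 triisopropyl{[(2R)-2,5,8-trimethyl-2-(4-methylpent-3-en-1-yl)chroman-6-yl]oxy}silane
Conditions: TIPSCl (1.3 equiv), imidazole (2.5 equiv), DMF, rt → 40 °C
Reagents that add atoms: chlorotriisopropylsilane, CC(C)[Si](Cl)(C(C)C)C(C)C
Why: Silylation of the phenol (the only hydroxyl) with a bulky silyl chloride and imidazole gives an aryl silyl ether that should withstand the oxidant, the ylide and the aqueous base of the coming steps.

Step 8
Reactants: 14 triisopropyl{[(2R)-2,5,8-trimethyl-2-(4-methylpent-3-en-1-yl)chroman-6-yl]oxy}silane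
Product: 16 (2E)-2-methyl-5-[(2R)-2,5,8-trimethyl-6-(triisopropylsilyloxy)chroman-2-yl]pent-2-enal, via E-allylic alcohol 15 (not isolated)
Conditions: SeO2 (0.3 equiv), t-BuOOH (5.5 M in decane, 3 equiv), salicylic acid (0.1 equiv), CH2Cl2, rt; filtration through silica; then MnO2 (15 equiv), CH2Cl2, rt
Reagents that add atoms: tert-butyl hydroperoxide (oxygen, relayed by SeO2), CC(C)(C)OO
Why: Selenium dioxide allylic oxidation (ene reaction then [2,3]-sigmatropic shift) attacks the methyl group trans to the chain at the disubstituted end of the trisubstituted alkene and should give the E allylic alcohol, which MnO2 oxidises to the E enal, so that the E geometry of C3'=C4' is fixed here.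

Step 9
Reactants: 16 (2E)-2-methyl-5-[(2R)-2,5,8-trimethyl-6-(triisopropylsilyloxy)chroman-2-yl]pent-2-enal
Product: 17 triisopropyl({(2R)-2,5,8-trimethyl-2-[(3E)-4-methylhexa-3,5-dien-1-yl]chroman-6-yl}oxy)silane
Conditions: Ph3PCH3Br (1.5 equiv), KN(SiMe3)2 (1.4 equiv), THF, 0 °C; then 16, −78 °C → rt
Reagents that add atoms: methyltriphenylphosphonium bromide, C[P+](c1ccccc1)(c1ccccc1)c1ccccc1.[Br-]
Why: Wittig methylenation of the enal, which has no α-hydrogen, with the unstabilised ylide builds C6' and the terminal 1,3-diene without touching the E trisubstituted alkene.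

Step 10
Reactants: 17 triisopropyl({(2R)-2,5,8-trimethyl-2-[(3E)-4-methylhexa-3,5-dien-1-yl]chroman-6-yl}oxy)silane; 5 (1E)-1-iodo-2,6-dimethylhepta-1,5-diene
Product: 19 triisopropyl({(2R)-2,5,8-trimethyl-2-[(3E,7E)-4,8,12-trimethyltrideca-3,7,11-trien-1-yl]chroman-6-yl}oxy)silane, via homoallylic borane 18 (not isolated)
Conditions: 9-BBN (0.5 M in THF, 1.15 equiv), THF, 0 °C → rt, 3 h; then 3 M aq. K3PO4 (3 equiv), 5 (1.2 equiv), Pd(dppf)Cl2 (5 mol%), AsPh3 (10 mol%), DMF, degassed, rt, 16 h
Reagents that add atoms: none
Why: 9-BBN adds its B–H bond syn across the monosubstituted C5'=C6' end of the 1,3-diene through a four-centre transition state that puts the bulky boron on the unsubstituted terminus C6', while the trisubstituted C3'=C4' alkene is too hindered to react, so homoallylic borane 18 forms; the base then turns 18 into a borate, zerovalent palladium inserts into the C–I bond of 5 with retention of alkene geometry, the primary alkyl group passes from boron to palladium, and reductive elimination forms the C6'–C7' bond. The closest known reaction types are the terminal-selective hydroboration of 1,3-dienes that carry one monosubstituted and one trisubstituted alkene (4,8-dimethylnona-1,3,7-triene is the standard case) and the B-alkyl Suzuki–Miyaura coupling of primary alkyl-9-BBN reagents with E-alkenyl iodides. No ring is closed and no stereocenter is created; C2 is remote and untouched. What is controlled is alkene geometry: the E C3'=C4' alkene (from step 8) is a spectator, and the E C7'=C8' alkene (from step 2) should pass through oxidative addition and reductive elimination without isomerisation. The step needs regio- and chemoselective monohydroboration, which the bulk of 9-BBN, the near-stoichiometric amount of reagent and the absence of any other unhindered alkene in 17 secure, and it needs reductive elimination to outrun β-hydride elimination from the homoallylpalladium intermediate, which the wide bite angle of dppf together with AsPh3 secures. Residual B–H is destroyed by the aqueous base before 5 is added, so the prenyl end of 5 is not hydroborated, and the aryl silyl ether should tolerate K3PO4 at room temperature.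

Step 11
Reactants: 19 triisopropyl({(2R)-2,5,8-trimethyl-2-[(3E,7E)-4,8,12-trimethyltrideca-3,7,11-trien-1-yl]chroman-6-yl}oxy)silane
Product: 20 (2R)-2,5,8-trimethyl-2-[(3E,7E)-4,8,12-trimethyltrideca-3,7,11-trien-1-yl]chroman-6-ol (β-tocotrienol)
Conditions: Bu4NF (1.2 equiv), THF, 0 °C → rt, argon; then H2O
Reagents that add atoms: none
Why: Fluoride attacks silicon and releases the phenoxide, the standard cleavage of an aryl silyl ether, which should leave the skipped triene and C2 unaffected, argon keeping the electron-rich chromanol from autoxidation.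

**Compound list**

1 | 6-methylhept-5-en-2-one | CC(=O)CCC=C(C)C | starting material
2 | diethyl 6-methylhepta-1,5-dien-2-yl phosphate (not isolated) | C=C(CCC=C(C)C)OP(=O)(OCC)OCC | intermediate
3 | 6-methylhept-5-en-1-yne | C#CCCC=C(C)C | intermediate
4 | [(1E)-2,6-dimethylhepta-1,5-dien-1-yl]dimethylalumane (not isolated) | CC(C)=CCC/C(C)=C/[Al](C)C | intermediate
5 | (1E)-1-iodo-2,6-dimethylhepta-1,5-diene | CC(C)=CCC/C(C)=C/I | intermediate
6 | 1,4-dimethoxy-2,5-dimethylbenzene | COc1cc(C)c(OC)cc1C | starting material
7 | 1-bromo-2,5-dimethoxy-3,6-dimethylbenzene | COc1cc(C)c(OC)c(Br)c1C | intermediate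
8 | (R)-linalool [(3R)-3,7-dimethylocta-1,6-dien-3-ol] | C=C[C@](C)(O)CCC=C(C)C | starting material
9 | (3S)-1-(9-borabicyclo[3.3.1]nonan-9-yl)-3,7-dimethyloct-6-en-3-ol (not isolated; same spatial arrangement as 8, the descriptor changes only because boron ranks below carbon) | C(C[C@](C)(O)CCC=C(C)C)B1C2CCCC1CCC2 | intermediate
10 | (3R)-1-(2,5-dimethoxy-3,6-dimethylphenyl)-3,7-dimethyloct-6-en-3-ol | COc1cc(C)c(OC)c(CC[C@](C)(O)CCC=C(C)C)c1C | intermediate
11 | 2-[(3R)-3-hydroxy-3,7-dimethyloct-6-en-1-yl]-3,6-dimethyl-1,4-benzoquinone | CC1=CC(=O)C(C)=C(CC[C@](C)(O)CCC=C(C)C)C1=O | intermediate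
12 | (2R)-8a-methoxy-2,5,8-trimethyl-2-(4-methylpent-3-en-1-yl)-2,3,4,8a-tetrahydro-6H-chromen-6-one (not isolated; mixture of C8a epimers) | COC12O[C@](C)(CCC=C(C)C)CCC1=C(C)C(=O)C=C2C | intermediate
13 | (2R)-2,5,8-trimethyl-2-(4-methylpent-3-en-1-yl)chroman-6-ol | CC(C)=CCC[C@]1(C)CCc2c(C)c(O)cc(C)c2O1 | intermediate
14 | triisopropyl{[(2R)-2,5,8-trimethyl-2-(4-methylpent-3-en-1-yl)chroman-6-yl]oxy}silane | CC(C)=CCC[C@]1(C)CCc2c(C)c(O[Si](C(C)C)(C(C)C)C(C)C)cc(C)c2O1 | intermediate
15 | (2E)-2-methyl-5-[(2R)-2,5,8-trimethyl-6-(triisopropylsilyloxy)chroman-2-yl]pent-2-en-1-ol (not isolated) | OC/C(C)=C/CC[C@]1(C)CCc2c(C)c(O[Si](C(C)C)(C(C)C)C(C)C)cc(C)c2O1 | intermediate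
16 | (2E)-2-methyl-5-[(2R)-2,5,8-trimethyl-6-(triisopropylsilyloxy)chroman-2-yl]pent-2-enal | O=C/C(C)=C/CC[C@]1(C)CCc2c(C)c(O[Si](C(C)C)(C(C)C)C(C)C)cc(C)c2O1 | intermediate
17 | triisopropyl({(2R)-2,5,8-trimethyl-2-[(3E)-4-methylhexa-3,5-dien-1-yl]chroman-6-yl}oxy)silane | C=C/C(C)=C/CC[C@]1(C)CCc2c(C)c(O[Si](C(C)C)(C(C)C)C(C)C)cc(C)c2O1 | intermediate
18 | 9-{(3E)-4-methyl-6-[(2R)-2,5,8-trimethyl-6-(triisopropylsilyloxy)chroman-2-yl]hex-3-en-1-yl}-9-borabicyclo[3.3.1]nonane (not isolated) | C(C/C(C)=C/CC[C@]1(C)CCc2c(C)c(O[Si](C(C)C)(C(C)C)C(C)C)cc(C)c2O1)B1C2CCCC1CCC2 | intermediate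
19 | triisopropyl({(2R)-2,5,8-trimethyl-2-[(3E,7E)-4,8,12-trimethyltrideca-3,7,11-trien-1-yl]chroman-6-yl}oxy)silane | CC(C)=CCC/C(C)=C/CC/C(C)=C/CC[C@]1(C)CCc2c(C)c(O[Si](C(C)C)(C(C)C)C(C)C)cc(C)c2O1 | intermediate
20 | (2R)-2,5,8-trimethyl-2-[(3E,7E)-4,8,12-trimethyltrideca-3,7,11-trien-1-yl]chroman-6-ol (β-tocotrienol) | CC(C)=CCC/C(C)=C/CC/C(C)=C/CC[C@]1(C)CCc2c(C)c(O)cc(C)c2O1 | target

**Step count**

Total step count: 11. Longest linear sequence: 9 steps (steps 3 to 11, from 6 to 20).

**Steps most likely to fail, with fallbacks**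

Step 6 (closure of ring B). Ketalisation may stop short or go to the wrong place (dimethyl ketal at the less hindered C6 carbonyl, or conjugate addition of methanol at C7). During the reduction the ring oxygen may leave instead of methoxide, which would open ring B again. The fallback sets out from 11 and comes back to the route at 14. It forms the O1–C8a bond on the aromatic ring by palladium catalysis instead of on the quinone.
- 11 is reduced with aq. Na2S2O4 (Et2O/H2O, argon) to 2-[(3R)-3-hydroxy-3,7-dimethyloct-6-en-1-yl]-3,6-dimethylbenzene-1,4-diol F1.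
- The less hindered phenol (the one between CH3 and H, the future C6–OH) is silylated with TIPSCl and imidazole in DMF at 0 °C to 2-[(3R)-3-hydroxy-3,7-dimethyloct-6-en-1-yl]-3,6-dimethyl-4-(triisopropylsilyloxy)phenol F2.
- The remaining di-ortho-substituted phenol is converted with NaH and PhNTf2 in THF into the aryl triflate F3; the tertiary alcohol should not be sulfonylated.
- Intramolecular C–O coupling of the tertiary alkoxide with the aryl triflate (Pd(OAc)2, 2-(di-tert-butylphosphino)-1,1'-binaphthyl, Cs2CO3, toluene, 80 °C) should close ring B with the tertiary C–O bond intact and give 14 directly, so that step 7 is not needed.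

Step 10 (key step). Hydroboration may not stop after one addition at C6' (second hydroboration, or boron at C5'). In the coupling, slow transfer of the alkyl group from boron may let protodeboronation or β-hydride elimination from the alkylpalladium species compete. The fallback sets out from 17 and comes back at 19. It separates the two events and uses zinc in place of boron for the bond formation.
- 17 is hydroborated to 18 as before and oxidised in the flask (NaBO3·4H2O, THF/H2O) to (3E)-4-methyl-6-[(2R)-2,5,8-trimethyl-6-(triisopropylsilyloxy)chroman-2-yl]hex-3-en-1-ol F4, which can be freed from regioisomers by chromatography.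
- I2, PPh3 and imidazole in CH2Cl2 should give the corresponding primary iodide F5.
- Halogen–lithium exchange (t-BuLi, 2 equiv, Et2O, −78 °C) followed by ZnBr2 in THF gives the homoallylzinc bromide F6.
- Negishi alkyl–alkenyl coupling of F6 with 5 under Pd(PPh3)4 in THF at rt should give 19 with both alkene geometries retained.

Step 4 (aryl–alkyl coupling). Transfer of the γ-hydroxyalkyl group from boron to the crowded arylpalladium centre may be slow, so that debromination of 7 and protodeboronation take over. The fallback sets out from 7 and 8 and comes back at 10. It uses no organometallic partner.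
- Heck reaction of 7 with 8 (Pd2(dba)3, P(t-Bu)3, Cy2NMe, dioxane, 90 °C) should give (1E,3R)-1-(2,5-dimethoxy-3,6-dimethylphenyl)-3,7-dimethylocta-1,6-dien-3-ol F7, because the carbinol carbon has no hydrogen and β-hydride elimination can only lead to the E styrene.
- Diimide (2-nitrobenzenesulfonohydrazide, Et3N, CH2Cl2, rt) should reduce the disubstituted styrene alkene much faster than the trisubstituted one and give 10.

Further compounds
F1 | step 6 | 2-[(3R)-3-hydroxy-3,7-dimethyloct-6-en-1-yl]-3,6-dimethylbenzene-1,4-diol | Cc1cc(O)c(C)c(CC[C@](C)(O)CCC=C(C)C)c1O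
F2 | step 6 | 2-[(3R)-3-hydroxy-3,7-dimethyloct-6-en-1-yl]-3,6-dimethyl-4-(triisopropylsilyloxy)phenol | Cc1cc(O[Si](C(C)C)(C(C)C)C(C)C)c(C)c(CC[C@](C)(O)CCC=C(C)C)c1O
F3 | step 6 | 2-[(3R)-3-hydroxy-3,7-dimethyloct-6-en-1-yl]-3,6-dimethyl-4-(triisopropylsilyloxy)phenyl trifluoromethanesulfonate | Cc1cc(O[Si](C(C)C)(C(C)C)C(C)C)c(C)c(CC[C@](C)(O)CCC=C(C)C)c1OS(=O)(=O)C(F)(F)F
F4 | step 10 | (3E)-4-methyl-6-[(2R)-2,5,8-trimethyl-6-(triisopropylsilyloxy)chroman-2-yl]hex-3-en-1-ol | OCC/C(C)=C/CC[C@]1(C)CCc2c(C)c(O[Si](C(C)C)(C(C)C)C(C)C)cc(C)c2O1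
F5 | step 10 | {[(2R)-2-[(3E)-6-iodo-4-methylhex-3-en-1-yl]-2,5,8-trimethylchroman-6-yl]oxy}triisopropylsilane | ICC/C(C)=C/CC[C@]1(C)CCc2c(C)c(O[Si](C(C)C)(C(C)C)C(C)C)cc(C)c2O1
F6 | step 10 | bromo{(3E)-4-methyl-6-[(2R)-2,5,8-trimethyl-6-(triisopropylsilyloxy)chroman-2-yl]hex-3-en-1-yl}zinc | Br[Zn]CC/C(C)=C/CC[C@]1(C)CCc2c(C)c(O[Si](C(C)C)(C(C)C)C(C)C)cc(C)c2O1
F7 | step 4 | (1E,3R)-1-(2,5-dimethoxy-3,6-dimethylphenyl)-3,7-dimethylocta-1,6-dien-3-ol | COc1cc(C)c(OC)c(/C=C/[C@](C)(O)CCC=C(C)C)c1C
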